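**The choice.** I reckon this flask by partner against substrate, not by the clock.

- Monday's: substrate 1 M; partner 0.70 equiv; second reagent 0.75 equiv; run made earlier
- flask: substrate 1.0 M; partner 0.700 equiv; second reagent 1.50 equiv; time 8.0 min

Monday's run (percent of the substrate charged)

| time / s | side product B / % | side product A / % | target / % | substrate / % | isomer of the product / % | intermediate / % |
|---|---|---|---|---|---|---|
| 10.0 | 0 | 0 | 0 | 85.4 | 0.2 | 13.8 |
| 15.0 | 0 | 0.3 | 0 | 79.7 | 0.2 | 19.6 |
| 25.0 | 0.1 | 1.1 | 0.9 | 71.3 | 0 | 28.2 |
| 40.0 | 0 | 0.8 | 0.6 | 62.2 | 1.0 | 37.8 |
| 60.0 | 0.6 | 1.4 | 0 | 52.8 | 0 | 44.6 |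
| 80.0 | 0 | 0.4 | 0.4 | 48.5 | 0.4 | 50.6 |
| 90.0 | 0 | 1.6 | 1.2 | 45.2 | 0 | 51.6 |

(readings scatter by 0.5 percentage points)

- a species is counted by the substrate in it: one side product B counts as two

1. the species that holds most of what was charged as substrate, at 8.0 min (side product A / side product B / target / intermediate / isomer of the product / substrate)
2. the largest share itself, whichever of these holds it, in percent of the substrate charged

**One number.** Each substrate turned into intermediate takes one partner. Let D be the natural logarithm of how far the ratio of partner to substrate has fallen since charging. Monday's last reading gives 0.733. With these charges D grows in step with time, and I assume second reagent leaves this step alone, so this flask reaches D = 3.91.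

**Reading it.** That ratio falls 49.9-fold, so partner, the limiting reagent, has made 69.6% of intermediate, with 30.4% of substrate unreacted.

**The test.** One number isn't enough: Monday's last substrate and intermediate readings sum 3.2 percentage points short of the charge, and D counts making, not loss. I commit to intermediate, somewhat under 69.6%. The forecast says intermediate at 42%, lower than mine: “That still exceeds the remaining substrate.”

**The flask.** The intermediate holds 59.4%, and substrate 23.1%.

    substrate + partner → intermediate (k = 1.50 L mol⁻¹ min⁻¹)
    second reagent + intermediate → target (k = 0.0349 L mol⁻¹ min⁻¹)
    substrate + second reagent → side product A (k = 0.0243 L mol⁻¹ min⁻¹)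
    target ⇌ isomer of the product (K = 0.147, k = 0.0711 min⁻¹)
    substrate + target → side product B (k = 0.247 L mol⁻¹ min⁻¹)
    2 second reagent → homo dimer (k = 0.110 L mol⁻¹ min⁻¹)

**The gap.** Early in this flask, substrate's half-life by the step to intermediate is 0.66 min with the charges as they stood, shorter than the 16 min of intermediate's step to target at 0.576 min. But at 8.00 min, with partner down to 1.42% of its charge, this flask makes intermediate at only 0.466 of the rate at which it uses it up, and intermediate stands 10 points under the 69.6% that D = 3.91 gave. With 0.420 equiv of partner, D becomes 7.56, giving 42.0% made; that flask holds 35.9% intermediate, and substrate leads at 47.5%.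

The data are simulated for substances that don't exist; scatter was added.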